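The tetramethylcyclohexenedione ring is opened between its C1 ketone carbon, the carbonyl flanked by both quaternary carbons, and the quaternary C6 next to the enol carbon C5. The seco form is an open-chain 3,5-dioxo ester in which C6 is still an isopropyl methine. A dianion Dieckmann closure then forges the six-membered ring and the fully substituted C6 in one operation; it exploits the 1,3-dicarbonyl relationship C5(O)–C6–C1(=O) and the quaternary C2, which leaves that methine as the only second enolisable site. The base-labile benzylic stereocentre is installed last, by a catalytic enantioselective Friedel–Crafts-type Michael addition of the acylphloroglucinol to the isobutylidene trione.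

Key step: step 2

Assumption: (R)-TRIP is taken to be the catalyst enantiomer that leads to the (S)-configured centre; if the first run shows the opposite sense of induction, (S)-TRIP is used in the same step. The (S) descriptor refers to the enol tautomer as drawn.

Step 1
Reactants: 1 ethyl 2,2-dimethyl-3-oxobutanoate; 2 isobutyryl chloride (2-methylpropanoyl chloride)
Product: 3 ethyl 2,2,6-trimethyl-3,5-dioxoheptanoate
Conditions: 1 (2.0 equiv), LiN(SiMe3)2 (LiHMDS, 2.1 equiv), toluene/THF, 0 °C; then 2 (1.0 equiv), 0 °C → rt; 1 M HCl
Reagents that add atoms: none
Why: Crossed Claisen-type C-acylation of a ketone lithium enolate with an acid chloride, in which the methyl group is the only enolisable position of 1 and the second equivalent of enolate deprotonates the acidic 1,3-diketone as it forms, which should suppress double acylation.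

Step 2
Reactants: 3 ethyl 2,2,6-trimethyl-3,5-dioxoheptanoate
Product: 5 syncarpic acid (5-hydroxy-2,2,6,6-tetramethylcyclohex-4-ene-1,3-dione), via dilithium dienediolate 4 (not isolated)
Conditions: LiN(i-Pr)2 (LDA, 2.4 equiv), THF, −78 °C → rt; then 2 M HCl
Reagents that add atoms: none
Why: The first equivalent of base removes the acidic C4–H between the two ketones and the second removes the only other enolisable hydrogen, the isopropyl methine, to give dienediolate 4, whose tertiary terminal carbon adds to the ester carbonyl and expels ethoxide. The closest known reaction type is the Dieckmann condensation, here in the form of the terminal acylation of a 1,3-diketone dianion by an ester. The carbocycle closes in a 6-(enolexo)-exo-trig mode, helped by the two gem-dimethyl groups, and the product leaves as the lithium enolate of a vinylogous acid, which should make the closure irreversible. No stereocentre is formed, because the new quaternary carbon carries two methyl groups. The step needs site selectivity only: C2 of 3 is quaternary, so no other carbanion can form at the second deprotonation, and the central carbanion could reach the ester only through a four-membered ring.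

Step 3
Reactants: 5 syncarpic acid; 6 isobutyraldehyde (2-methylpropanal)
Product: 8 2,2,4,4-tetramethyl-6-(2-methylpropylidene)cyclohexane-1,3,5-trione, via Mannich base 7 (not isolated)
Conditions: piperidine (1.1 equiv), CH2Cl2, rt; then 1 M HCl wash, 0 °C; used directly
Reagents that add atoms: none
Why: Knoevenagel condensation run through the Mannich base, in which the enol of 5 traps the piperidine-derived iminium ion as 7 and acid then expels piperidine by β-elimination, the stoichiometric amine keeping free 5 from adding to 8.

Step 4
Reactants: 9 2,4,6-trihydroxytoluene (2-methylbenzene-1,3,5-triol); 2 isobutyryl chloride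
Product: 10 2-methyl-1-(2,4,6-trihydroxy-3-methylphenyl)propan-1-one
Conditions: AlCl3 (4 equiv), PhNO2, 0 → 65 °C; ice/aq. HCl
Reagents that add atoms: none
Why: Friedel–Crafts acylation of the electron-rich methylphloroglucinol at one of its two equivalent free ring positions, after which the acyl group deactivates the ring and should stop the reaction at monoacylation.

Step 5
Reactants: 8 2,2,4,4-tetramethyl-6-(2-methylpropylidene)cyclohexane-1,3,5-trione; 10 2-methyl-1-(2,4,6-trihydroxy-3-methylphenyl)propan-1-one
Product: 11 5-hydroxy-2,2,6,6-tetramethyl-4-{(1S)-2-methyl-1-[2,4,6-trihydroxy-3-methyl-5-(2-methylpropanoyl)phenyl]propyl}cyclohex-4-ene-1,3-dione (target)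
Conditions: (R)-TRIP [(R)-3,3'-bis(2,4,6-triisopropylphenyl)-1,1'-binaphthyl-2,2'-diyl hydrogen phosphate] (10 mol %), CH2Cl2/toluene, −40 °C
Reagents that add atoms: none
Why: Chiral Brønsted acid-catalysed asymmetric Friedel–Crafts-type Michael addition, in which the phosphoric acid hydrogen-bonds to a ring carbonyl of 8 and through its P=O to a phenolic OH of 10, so that the only free ring carbon of 10 attacks one enantiotopic face of the alkylidene β-carbon inside the chiral pocket and the (S)-centre is set under catalyst control, the low temperature holding back the uncatalysed addition.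

Compound list
1 | ethyl 2,2-dimethyl-3-oxobutanoate | CCOC(=O)C(C)(C)C(C)=O | starting material
2 | isobutyryl chloride (2-methylpropanoyl chloride) | CC(C)C(Cl)=O | starting material
3 | ethyl 2,2,6-trimethyl-3,5-dioxoheptanoate | CCOC(=O)C(C)(C)C(=O)CC(=O)C(C)C | intermediate
4 | dilithium dienediolate of 3 (dilithium 7-ethoxy-2,6,6-trimethyl-7-oxohepta-2,4-diene-3,5-diolate) | [Li+].[Li+].CCOC(=O)C(C)(C)C([O-])=CC([O-])=C(C)C | intermediate (not isolated)
5 | syncarpic acid (5-hydroxy-2,2,6,6-tetramethylcyclohex-4-ene-1,3-dione, enol form of 2,2,4,4-tetramethylcyclohexane-1,3,5-trione) | CC1(C)C(O)=CC(=O)C(C)(C)C1=O | intermediate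
6 | isobutyraldehyde (2-methylpropanal) | CC(C)C=O | starting material
7 | Mannich base, 5-hydroxy-2,2,6,6-tetramethyl-4-[2-methyl-1-(piperidin-1-yl)propyl]cyclohex-4-ene-1,3-dione (racemic) | CC(C)C(N1CCCCC1)C1=C(O)C(C)(C)C(=O)C(C)(C)C1=O | intermediate (not isolated)
8 | 2,2,4,4-tetramethyl-6-(2-methylpropylidene)cyclohexane-1,3,5-trione | CC(C)C=C1C(=O)C(C)(C)C(=O)C(C)(C)C1=O | intermediate
9 | 2,4,6-trihydroxytoluene (2-methylbenzene-1,3,5-triol) | Cc1c(O)cc(O)cc1O | starting material
10 | 2-methyl-1-(2,4,6-trihydroxy-3-methylphenyl)propan-1-one | Cc1c(O)cc(O)c(C(=O)C(C)C)c1O | intermediate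
11 | 5-hydroxy-2,2,6,6-tetramethyl-4-{(1S)-2-methyl-1-[2,4,6-trihydroxy-3-methyl-5-(2-methylpropanoyl)phenyl]propyl}cyclohex-4-ene-1,3-dione | Cc1c(O)c(C(=O)C(C)C)c(O)c([C@@H](C2=C(O)C(C)(C)C(=O)C(C)(C)C2=O)C(C)C)c1O | target

Total step count: 5. Longest linear sequence: 4 steps (steps 1, 2, 3 and 5); step 4 prepares the second fragment.

Steps most likely to fail

Step 5. The uncatalysed addition of 10 to the very electrophilic 8 may compete with the catalysed pathway and give poor facial selectivity, and reversible retro-Michael cleavage may erode the enantiomeric purity during work-up. The fallback sets out from 8 and 10, which are combined without a chiral catalyst (i-Pr2NEt cat., THF, rt) to give rac-11 F1. This is resolved by preparative supercritical-fluid chromatography on an amylose tris(3,5-dimethylphenylcarbamate) phase, and the route is rejoined at 11. The unwanted ent-11 F2 should be returned to F1 by base-induced retro-Michael/Michael equilibration (DBU cat., THF, 40 °C) and resolved again.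

Step 2. The second deprotonation, at a hindered methine of an already anionic enolate, may be slow, so that the closure stalls at the monoenolate of 3. The fallback sets out from 3 and masks the acidic central position: trimethyl orthoformate, cat. p-TsOH, MeOH, reflux should give a mixture of the two enol ethers, ethyl 5-methoxy-2,2,6-trimethyl-3-oxohept-4-enoate F3 and ethyl 3-methoxy-2,2,6-trimethyl-5-oxohept-3-enoate F4, which need not be separated. Each has the isopropyl methine as its only acidic hydrogen (γ in F3, α' in F4). One equivalent of LiN(i-Pr)2 (THF, −78 → 0 °C) should therefore close the same ring bond from either isomer, as a monoanion Dieckmann condensation, to give 5-methoxy-2,2,6,6-tetramethylcyclohex-4-ene-1,3-dione F5. Hydrolysis of the enol ether (2 M HCl, THF, 50 °C) returns to the route at 5.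

Step 1. O-acylation of the enolate and double acylation may compete with the wanted C-acylation. The fallback sets out from 1 and builds the diketone by aldol addition and oxidation: LiN(i-Pr)2, THF, −78 °C, then isobutyraldehyde 6 and a cold AcOH quench should give ethyl 5-hydroxy-2,2,6-trimethyl-3-oxoheptanoate F6. Oxidation of F6 with Dess–Martin periodinane (NaHCO3, CH2Cl2, rt) returns to the route at 3.

Further compounds
F1 | step 5 | rac-11 (racemate of 11) | Cc1c(O)c(C(=O)C(C)C)c(O)c(C(C2=C(O)C(C)(C)C(=O)C(C)(C)C2=O)C(C)C)c1O
F2 | step 5 | ent-11 ((R)-enantiomer of 11) | Cc1c(O)c(C(=O)C(C)C)c(O)c([C@H](C2=C(O)C(C)(C)C(=O)C(C)(C)C2=O)C(C)C)c1O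
F3 | step 2 | ethyl 5-methoxy-2,2,6-trimethyl-3-oxohept-4-enoate (double-bond geometry not defined) | CCOC(=O)C(C)(C)C(=O)C=C(OC)C(C)C
F4 | step 2 | ethyl 3-methoxy-2,2,6-trimethyl-5-oxohept-3-enoate (double-bond geometry not defined) | CCOC(=O)C(C)(C)C(OC)=CC(=O)C(C)C
F5 | step 2 | 5-methoxy-2,2,6,6-tetramethylcyclohex-4-ene-1,3-dione | COC1=CC(=O)C(C)(C)C(=O)C1(C)C
F6 | step 1 | ethyl 5-hydroxy-2,2,6-trimethyl-3-oxoheptanoate (racemic) | CCOC(=O)C(C)(C)C(=O)CC(O)C(C)C
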